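C1 = CO2H, C2=C3–C4=C5 = diene, C6 bears the C1′H(OH)CH3 branch, C7 (Me), C8H2, C9 (Me), C10 (OH), C11H2, C12 = aryl ketone.
**Cuts:** C4=C5 (vinylogous HWE), then C9–C10 (1,2-shift from boron to carbon), then C6–C1′ (syn aldol), C7–C8 (conjugate allylation) and C9–B (Markovnikov protoboration of the allyl terminus).
**Forward:** the crotonyl imide gains C7–C8, then C6–C1′, then C9–B, which gives the C5–C9 boronic ester 13. Nitro keto ester 14 gives the C10–C12 aryl benzoate 20. Compounds 13 and 20 are joined at C9–C10, the C1–C4 dienoate is added last, and one acid treatment unmasks everything.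
**Stereochemistry:** one (R)-benzyloxazolidinone sets C7 (chelate-controlled allylation) and C6/C1′ (Evans syn aldol). A chiral NHC–Cu catalyst sets C9, (−)-sparteine sets C10, and the phosphonate sets the diene geometry.
**Enabling feature:** C10 is a CH(OH) between the C9 methine and the C11 methylene, with its oxygen 1,3 to the C12 carbonyl. C8 is CH2, so no enolate is available at C9. With C12 locked in a 1,3-dioxolane ring, an α-oxygenated C10 carbanion has no β-leaving group, so boron can carry C9 onto C10 and is then exchanged for the C10 hydroxyl.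

Key step: step 12

Assumption: the sense of induction of the (ANIPE)CuCl catalyst is taken from simple α-olefins and the ligand antipode is chosen accordingly. The remote centres of 12 are taken not to override it.

Step 1
Reactants: 1 (R)-4-benzyl-1,3-oxazolidin-2-one; 2 (E)-but-2-enoyl chloride
Product: 4 (R)-4-benzyl-3-[(E)-but-2-enoyl]-1,3-oxazolidin-2-one, via lithium oxazolidinide 3 (not isolated)
Conditions: n-BuLi, THF, −78 °C; then 2, −78 → 0 °C
Reagents that add atoms: none
Why: N-acylation of the lithiated oxazolidinone by the acid chloride is the standard imide formation and touches no stereocentre.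

Step 2
Reactants: 4 (R)-4-benzyl-3-[(E)-but-2-enoyl]-1,3-oxazolidin-2-one; 5 allyltrimethylsilane
Product: 6 (R)-4-benzyl-3-[(3R)-3-methylhex-5-enoyl]-1,3-oxazolidin-2-one
Conditions: TiCl4, CH2Cl2, −78 °C; aq. NH4Cl
Reagents that add atoms: none
Why: In this Hosomi–Sakurai conjugate allylation TiCl4 chelates both imide carbonyls and fixes the s-cis enoyl conformer, so the allylsilane should attack the face opposite the benzyl group and set C7 as R.

Step 3
Reactants: 6 (R)-4-benzyl-3-[(3R)-3-methylhex-5-enoyl]-1,3-oxazolidin-2-one; 7 acetaldehyde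
Product: 10 (R)-4-benzyl-3-{(2R,3S)-3-hydroxy-2-[(2R)-pent-4-en-2-yl]butanoyl}-1,3-oxazolidin-2-one, via boron enolate 8 (not isolated), via boron aldolate 9 (not isolated)
Conditions: n-Bu2BOTf, Et3N, CH2Cl2, −78 → 0 °C; 7, −78 → 0 °C; pH 7 buffer, MeOH, 30% H2O2, 0 °C
Reagents that add atoms: none
Why: In this Evans syn aldol the Z-boron enolate reacts through a chair transition state with the auxiliary dipole opposed, so the (R)-auxiliary should set C6 and C1′ together (2R,3S in 10) and override the C7 centre.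

Step 4
Reactants: 10 (R)-4-benzyl-3-{(2R,3S)-3-hydroxy-2-[(2R)-pent-4-en-2-yl]butanoyl}-1,3-oxazolidin-2-one
Product: 11 (2S,3S)-2-[(2R)-pent-4-en-2-yl]butane-1,3-diol
Conditions: LiBH4, Et2O–MeOH, 0 °C
Reagents that add atoms: none
Why: Reductive cleavage of an N-acyl oxazolidinone with LiBH4 takes the exocyclic carbonyl to the primary alcohol without epimerising C6 and leaves the alkene alone.

Step 5
Reactants: 11 (2S,3S)-2-[(2R)-pent-4-en-2-yl]butane-1,3-diol
Product: 12 (4R,5S,6S)-6-(tert-butyldimethylsilyloxy)-5-[(tert-butyldimethylsilyloxy)methyl]-4-methylhept-1-ene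
Conditions: TBSOTf, 2,6-lutidine, CH2Cl2, 0 °C
Reagents that add atoms: tert-butyldimethylsilyl triflate, CC(C)(C)[Si](C)(C)OS(=O)(=O)C(F)(F)F
Why: Silyl ether formation with the silyl triflate covers both hydroxyls, the hindered secondary one included, with groups inert to organolithiums.

Step 6
Reactants: 12 (4R,5S,6S)-6-(tert-butyldimethylsilyloxy)-5-[(tert-butyldimethylsilyloxy)methyl]-4-methylhept-1-ene
Product: 13 2-{(2S,4R,5S,6S)-6-(tert-butyldimethylsilyloxy)-5-[(tert-butyldimethylsilyloxy)methyl]-4-methylheptan-2-yl}-4,4,5,5-tetramethyl-1,3,2-dioxaborolane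
Conditions: (ANIPE)CuCl (5 mol %, antipode that gives the S boronate), NaOt-Bu (cat.), B2pin2, MeOH, hexane, rt
Reagents that add atoms: bis(pinacolato)diboron, CC1(C)OB(OC1(C)C)B1OC(C)(C)C(C)(C)O1
Why: In this NHC–copper-catalysed enantioselective Markovnikov protoboration of an α-olefin, borylcupration puts boron on the internal carbon and MeOH protonates the C–Cu bond, so the chiral carbene should set C9 as S.

Step 7
Reactants: 14 ethyl 3-(4-nitrophenyl)-3-oxopropanoate
Product: 15 ethyl 2-[2-(4-nitrophenyl)-1,3-dioxolan-2-yl]acetate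
Conditions: ethylene glycol, p-TsOH (cat.), toluene, reflux, Dean–Stark
Reagents that add atoms: ethylene glycol, OCCO
Why: Acid-catalysed ketalisation with azeotropic removal of water should go well because the nitro group keeps the aryl ketone electrophilic.

Step 8
Reactants: 15 ethyl 2-[2-(4-nitrophenyl)-1,3-dioxolan-2-yl]acetate
Product: 17 ethyl 2-(2-{4-[(tert-butoxycarbonyl)amino]phenyl}-1,3-dioxolan-2-yl)acetate, via aniline 16 (not isolated)
Conditions: H2 (1 atm), Pd/C, Boc2O, EtOAc, rt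
Reagents that add atoms: di-tert-butyl dicarbonate, CC(C)(C)OC(=O)OC(=O)OC(C)(C)C
Why: Catalytic hydrogenation of the nitroarene gives an electron-rich aniline that is acylated in situ by Boc2O under neutral conditions, which spare the dioxolane.

Step 9
Reactants: 17 ethyl 2-(2-{4-[(tert-butoxycarbonyl)amino]phenyl}-1,3-dioxolan-2-yl)acetate
Product: 18 tert-butyl N-{4-[2-(2-hydroxyethyl)-1,3-dioxolan-2-yl]phenyl}carbamate
Conditions: LiAlH4, THF, 0 °C
Reagents that add atoms: none
Why: Hydride reduction of the ester gives the primary alcohol, while the carbamate is shielded as its N-anion at this temperature.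

Step 10
Reactants: 18 tert-butyl N-{4-[2-(2-hydroxyethyl)-1,3-dioxolan-2-yl]phenyl}carbamate; 19 2,4,6-triisopropylbenzoic acid
Product: 20 2-(2-{4-[(tert-butoxycarbonyl)amino]phenyl}-1,3-dioxolan-2-yl)ethyl 2,4,6-triisopropylbenzoate
Conditions: PPh3, DIAD, THF, 0 °C → rt
Reagents that add atoms: none
Why: Mitsunobu esterification activates the unhindered primary alcohol and not the hindered acid, and the much less acidic carbamate N–H should not compete.

Step 11
Reactants: 21 tert-butyl (E)-4-bromobut-2-enoate; 22 triethyl phosphite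
Product: 23 tert-butyl (E)-4-(diethoxyphosphoryl)but-2-enoate
Conditions: neat, 120 °C
Reagents that add atoms: none
Why: The Michaelis–Arbuzov reaction of the allylic bromide gives the phosphonate with the E alkene kept.

Step 12
Reactants: 20 2-(2-{4-[(tert-butoxycarbonyl)amino]phenyl}-1,3-dioxolan-2-yl)ethyl 2,4,6-triisopropylbenzoate; 13 2-{(2S,4R,5S,6S)-6-(tert-butyldimethylsilyloxy)-5-[(tert-butyldimethylsilyloxy)methyl]-4-methylheptan-2-yl}-4,4,5,5-tetramethyl-1,3,2-dioxaborolane
Product: 27 tert-butyl N-[4-(2-{(2R,3S,5R,6S,7S)-7-(tert-butyldimethylsilyloxy)-6-[(tert-butyldimethylsilyloxy)methyl]-2-hydroxy-3,5-dimethyloctyl}-1,3-dioxolan-2-yl)phenyl]carbamate, via dilithiated benzoate 24 (not isolated), via boronate complex 25 (not isolated), via homologated boronic ester 26 (not isolated)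
Conditions: 20, s-BuLi (2 equiv per 20), (−)-sparteine, Et2O, −78 °C; 13, −78 °C; → 35 °C; then NaOH, 30% H2O2, THF–H2O, 0 °C → rt
Reagents that add atoms: hydrogen peroxide, OO
Why: The first equivalent of s-BuLi removes the carbamate N–H and the second, bound to (−)-sparteine and held at the benzoate carbonyl, removes the pro-S hydrogen at C10 to give the configurationally stable (S)-organolithium 24, which adds to the vacant boron orbital of 13 with retention to give boronate 25; on warming, C9 migrates from boron to C10 antiperiplanar to the leaving triisopropylbenzoate (retention at C9, inversion at C10), which forms the C9–C10 bond in 26, and alkaline H2O2 then exchanges boron for hydroxyl with retention. The closest known reaction type is lithiation–borylation (a Matteson-type 1,2-metallate rearrangement) of secondary alkyl pinacol boronic esters with sparteine-ligated lithiated primary 2,4,6-triisopropylbenzoates, followed by oxidation. No ring is closed in this step. C10 (R) is the only new stereocentre and is set by the chiral diamine alone, while C9 (S) is carried over from 13 by the stereospecific shift, so the anti C9-methyl/C10-hydroxyl pair does not depend on substrate bias. The step needs deprotonation at C10 only and migration of carbon rather than of a pinacol oxygen: the benzoate carbonyl directs the base to C10, the N-lithiated carbamate, the silyl ethers and the dioxolane offer no competing acidic or electrophilic site, C11 bears no leaving group so 24 cannot eliminate, and the good benzoate leaving group lets the hindered boronate rearrange without a Lewis acid that would endanger the dioxolane.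

Step 13
Reactants: 27 tert-butyl N-[4-(2-{(2R,3S,5R,6S,7S)-7-(tert-butyldimethylsilyloxy)-6-[(tert-butyldimethylsilyloxy)methyl]-2-hydroxy-3,5-dimethyloctyl}-1,3-dioxolan-2-yl)phenyl]carbamate
Product: 28 tert-butyl N-[4-(2-{(2R,3S,5R,6S,7S)-7-(tert-butyldimethylsilyloxy)-2-hydroxy-6-(hydroxymethyl)-3,5-dimethyloctyl}-1,3-dioxolan-2-yl)phenyl]carbamate
Conditions: HF·pyridine, pyridine, THF, 0 °C
Reagents that add atoms: none
Why: Buffered fluoride desilylation should cleave the primary silyl ether well before the hindered secondary one, and the medium is too weakly acidic to open the dioxolane or the Boc group.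

Step 14
Reactants: 28 tert-butyl N-[4-(2-{(2R,3S,5R,6S,7S)-7-(tert-butyldimethylsilyloxy)-2-hydroxy-6-(hydroxymethyl)-3,5-dimethyloctyl}-1,3-dioxolan-2-yl)phenyl]carbamate
Product: 29 tert-butyl N-[4-(2-{(2R,3S,5R,6R,7S)-7-(tert-butyldimethylsilyloxy)-6-formyl-2-hydroxy-3,5-dimethyloctyl}-1,3-dioxolan-2-yl)phenyl]carbamate
Conditions: TEMPO (cat.), PhI(OAc)2, CH2Cl2, rt
Reagents that add atoms: none
Why: The oxoammonium (TEMPO/PhI(OAc)2) oxidation prefers the primary alcohol on steric grounds, so the C10 carbinol should stay untouched and C6 should not epimerise in the near-neutral medium.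

Step 15
Reactants: 29 tert-butyl N-[4-(2-{(2R,3S,5R,6R,7S)-7-(tert-butyldimethylsilyloxy)-6-formyl-2-hydroxy-3,5-dimethyloctyl}-1,3-dioxolan-2-yl)phenyl]carbamate; 23 tert-butyl (E)-4-(diethoxyphosphoryl)but-2-enoate
Product: 31 tert-butyl (2E,4E,6S,7R,9S,10R)-11-(2-{4-[(tert-butoxycarbonyl)amino]phenyl}-1,3-dioxolan-2-yl)-6-[(1S)-1-(tert-butyldimethylsilyloxy)ethyl]-10-hydroxy-7,9-dimethylundeca-2,4-dienoate, via lithiated phosphonate 30 (not isolated)
Conditions: 23 (excess), LiHMDS, THF, −78 °C; 29, −78 → 0 °C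
Reagents that add atoms: none
Why: The vinylogous Horner–Wadsworth–Emmons olefination of the stabilised allylic phosphonate anion should form the new C4=C5 bond as E and keep C2=C3 as E, and the C12 ketal rules out a retro-aldol at the free C10 hydroxyl.

Step 16
Reactants: 31 tert-butyl (2E,4E,6S,7R,9S,10R)-11-(2-{4-[(tert-butoxycarbonyl)amino]phenyl}-1,3-dioxolan-2-yl)-6-[(1S)-1-(tert-butyldimethylsilyloxy)ethyl]-10-hydroxy-7,9-dimethylundeca-2,4-dienoate
Product: 32 (2E,4E,6S,7R,9S,10R)-12-(4-aminophenyl)-10-hydroxy-6-[(1S)-1-hydroxyethyl]-7,9-dimethyl-12-oxododeca-2,4-dienoic acid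
Conditions: TFA, CH2Cl2, H2O, 0 °C → rt; aq. NaHCO3 to pH 5
Reagents that add atoms: water, O
Why: Global acidolysis works because all four masks are acid-labile (tert-butyl ester, Boc, silyl ether and the dioxolane of an electron-rich aryl ketone), and no stereocentre is adjacent to a cation-forming site.

Compound list
1 | (R)-4-benzyl-1,3-oxazolidin-2-one | O=C1N[C@H](Cc2ccccc2)CO1 | starting material
2 | (E)-but-2-enoyl chloride | C/C=C/C(=O)Cl | starting material
3 | N-lithio-(R)-4-benzyl-1,3-oxazolidin-2-one | [Li]N1C(=O)OC[C@H]1Cc1ccccc1 | intermediate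
4 | (R)-4-benzyl-3-[(E)-but-2-enoyl]-1,3-oxazolidin-2-one | C/C=C/C(=O)N1C(=O)OC[C@H]1Cc1ccccc1 | intermediate
5 | allyltrimethylsilane | C=CC[Si](C)(C)C | starting material
6 | (R)-4-benzyl-3-[(3R)-3-methylhex-5-enoyl]-1,3-oxazolidin-2-one | O=C(C[C@H](C)CC=C)N1C(=O)OC[C@H]1Cc1ccccc1 | intermediate
7 | acetaldehyde | CC=O | starting material
8 | (Z)-di-n-butylboron enolate of 6 | CCCCB(CCCC)O/C(=C\[C@H](C)CC=C)N1C(=O)OC[C@H]1Cc1ccccc1 | intermediate
9 | O-di-n-butylboryl derivative of 10 | C[C@H](OB(CCCC)CCCC)[C@H](C(=O)N1C(=O)OC[C@H]1Cc1ccccc1)[C@H](C)CC=C | intermediate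
10 | (R)-4-benzyl-3-{(2R,3S)-3-hydroxy-2-[(2R)-pent-4-en-2-yl]butanoyl}-1,3-oxazolidin-2-one | C[C@H](O)[C@H](C(=O)N1C(=O)OC[C@H]1Cc1ccccc1)[C@H](C)CC=C | intermediate
11 | (2S,3S)-2-[(2R)-pent-4-en-2-yl]butane-1,3-diol | C[C@H](O)[C@H](CO)[C@H](C)CC=C | intermediate
12 | (4R,5S,6S)-6-(tert-butyldimethylsilyloxy)-5-[(tert-butyldimethylsilyloxy)methyl]-4-methylhept-1-ene | C[C@H](O[Si](C)(C)C(C)(C)C)[C@H](CO[Si](C)(C)C(C)(C)C)[C@H](C)CC=C | intermediate
13 | 2-{(2S,4R,5S,6S)-6-(tert-butyldimethylsilyloxy)-5-[(tert-butyldimethylsilyloxy)methyl]-4-methylheptan-2-yl}-4,4,5,5-tetramethyl-1,3,2-dioxaborolane | C[C@H](O[Si](C)(C)C(C)(C)C)[C@H](CO[Si](C)(C)C(C)(C)C)[C@H](C)C[C@H](C)B1OC(C)(C)C(C)(C)O1 | intermediate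
14 | ethyl 3-(4-nitrophenyl)-3-oxopropanoate | CCOC(=O)CC(=O)c1ccc(cc1)[N+](=O)[O-] | starting material
15 | ethyl 2-[2-(4-nitrophenyl)-1,3-dioxolan-2-yl]acetate | CCOC(=O)CC1(OCCO1)c1ccc(cc1)[N+](=O)[O-] | intermediate
16 | ethyl 2-[2-(4-aminophenyl)-1,3-dioxolan-2-yl]acetate | CCOC(=O)CC1(OCCO1)c1ccc(N)cc1 | intermediate
17 | ethyl 2-(2-{4-[(tert-butoxycarbonyl)amino]phenyl}-1,3-dioxolan-2-yl)acetate | CCOC(=O)CC1(OCCO1)c1ccc(NC(=O)OC(C)(C)C)cc1 | intermediate
18 | tert-butyl N-{4-[2-(2-hydroxyethyl)-1,3-dioxolan-2-yl]phenyl}carbamate | OCCC1(OCCO1)c1ccc(NC(=O)OC(C)(C)C)cc1 | intermediate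
19 | 2,4,6-triisopropylbenzoic acid | CC(C)c1cc(C(C)C)c(C(=O)O)c(C(C)C)c1 | starting material
20 | 2-(2-{4-[(tert-butoxycarbonyl)amino]phenyl}-1,3-dioxolan-2-yl)ethyl 2,4,6-triisopropylbenzoate | CC(C)c1cc(C(C)C)c(C(=O)OCCC2(OCCO2)c2ccc(NC(=O)OC(C)(C)C)cc2)c(C(C)C)c1 | intermediate
21 | tert-butyl (E)-4-bromobut-2-enoate | CC(C)(C)OC(=O)/C=C/CBr | starting material
22 | triethyl phosphite | CCOP(OCC)OCC | starting material
23 | tert-butyl (E)-4-(diethoxyphosphoryl)but-2-enoate | CCOP(=O)(C/C=C/C(=O)OC(C)(C)C)OCC | intermediate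
24 | (S)-C10-lithio-N-lithio derivative of 20 | [Li][C@H](OC(=O)c1c(C(C)C)cc(C(C)C)cc1C(C)C)CC1(OCCO1)c1ccc(N([Li])C(=O)OC(C)(C)C)cc1 | intermediate
25 | lithium boronate from 24 and 13 (boron bound to C9 and C10) | [Li+].C[C@H](O[Si](C)(C)C(C)(C)C)[C@H](CO[Si](C)(C)C(C)(C)C)[C@H](C)C[C@H](C)[B-]1(OC(C)(C)C(C)(C)O1)[C@H](OC(=O)c1c(C(C)C)cc(C(C)C)cc1C(C)C)CC1(OCCO1)c1ccc(N([Li])C(=O)OC(C)(C)C)cc1 | intermediate
26 | (10R)-C10 pinacol boronic ester corresponding to 27 (N-lithiated) | C[C@H](O[Si](C)(C)C(C)(C)C)[C@H](CO[Si](C)(C)C(C)(C)C)[C@H](C)C[C@H](C)[C@H](B1OC(C)(C)C(C)(C)O1)CC1(OCCO1)c1ccc(N([Li])C(=O)OC(C)(C)C)cc1 | intermediate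
27 | tert-butyl N-[4-(2-{(2R,3S,5R,6S,7S)-7-(tert-butyldimethylsilyloxy)-6-[(tert-butyldimethylsilyloxy)methyl]-2-hydroxy-3,5-dimethyloctyl}-1,3-dioxolan-2-yl)phenyl]carbamate | C[C@H](O[Si](C)(C)C(C)(C)C)[C@H](CO[Si](C)(C)C(C)(C)C)[C@H](C)C[C@H](C)[C@H](O)CC1(OCCO1)c1ccc(NC(=O)OC(C)(C)C)cc1 | intermediate
28 | tert-butyl N-[4-(2-{(2R,3S,5R,6S,7S)-7-(tert-butyldimethylsilyloxy)-2-hydroxy-6-(hydroxymethyl)-3,5-dimethyloctyl}-1,3-dioxolan-2-yl)phenyl]carbamate | C[C@H](O[Si](C)(C)C(C)(C)C)[C@H](CO)[C@H](C)C[C@H](C)[C@H](O)CC1(OCCO1)c1ccc(NC(=O)OC(C)(C)C)cc1 | intermediate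
29 | tert-butyl N-[4-(2-{(2R,3S,5R,6R,7S)-7-(tert-butyldimethylsilyloxy)-6-formyl-2-hydroxy-3,5-dimethyloctyl}-1,3-dioxolan-2-yl)phenyl]carbamate | C[C@H](O[Si](C)(C)C(C)(C)C)[C@H](C=O)[C@H](C)C[C@H](C)[C@H](O)CC1(OCCO1)c1ccc(NC(=O)OC(C)(C)C)cc1 | intermediate
30 | C4-lithio derivative of 23 | CCOP(=O)(OCC)C([Li])/C=C/C(=O)OC(C)(C)C | intermediate
31 | tert-butyl (2E,4E,6S,7R,9S,10R)-11-(2-{4-[(tert-butoxycarbonyl)amino]phenyl}-1,3-dioxolan-2-yl)-6-[(1S)-1-(tert-butyldimethylsilyloxy)ethyl]-10-hydroxy-7,9-dimethylundeca-2,4-dienoate | C[C@H](O[Si](C)(C)C(C)(C)C)[C@H](/C=C/C=C/C(=O)OC(C)(C)C)[C@H](C)C[C@H](C)[C@H](O)CC1(OCCO1)c1ccc(NC(=O)OC(C)(C)C)cc1 | intermediate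
32 | (2E,4E,6S,7R,9S,10R)-12-(4-aminophenyl)-10-hydroxy-6-[(1S)-1-hydroxyethyl]-7,9-dimethyl-12-oxododeca-2,4-dienoic acid | C[C@H](O)[C@H](/C=C/C=C/C(=O)O)[C@H](C)C[C@H](C)[C@H](O)CC(=O)c1ccc(N)cc1 | target

Total step count: 16. Longest linear sequence: 11 steps (steps 1–6 and 12–16).

**Steps most likely to fail**

**Step 12.**
- The N-lithiated benzoate may precipitate or be deprotonated only in part.
- Chelation of lithium by a dioxolane oxygen may compete with the diamine and erode the discrimination of the two C10 hydrogens.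
- The hindered boronate may rearrange slowly, so that it reverts or a pinacol oxygen migrates.

The fallback sets out from 12 and 18 and comes back at 27.
- Tsuji–Wacker oxidation of 12 would give (4R,5S,6S)-6-(tert-butyldimethylsilyloxy)-5-[(tert-butyldimethylsilyloxy)methyl]-4-methylheptan-2-one F1.
- Kinetic enolisation at the methyl group (KHMDS, −78 °C) and trapping with N-(5-chloro-2-pyridyl)triflimide would give the terminal enol triflate (4R,5S,6S)-6-(tert-butyldimethylsilyloxy)-5-[(tert-butyldimethylsilyloxy)methyl]-4-methylhept-1-en-2-yl trifluoromethanesulfonate F2.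
- Dess–Martin oxidation of 18 would give tert-butyl N-{4-[2-(2-oxoethyl)-1,3-dioxolan-2-yl]phenyl}carbamate F3.
- A Ni/Cr-mediated Nozaki–Hiyama–Kishi coupling of F2 with F3 on a chiral sulfonamide–chromium complex forms the same C9–C10 bond under neutral conditions. It would give the (10R)-allylic alcohol tert-butyl N-[4-(2-{(2R,5R,6S,7S)-7-(tert-butyldimethylsilyloxy)-6-[(tert-butyldimethylsilyloxy)methyl]-2-hydroxy-5-methyl-3-methylideneoctyl}-1,3-dioxolan-2-yl)phenyl]carbamate F4.
- Hydroxyl-directed hydrogenation of its 1,1-disubstituted alkene with a cationic rhodium diphosphine catalyst should place the C9 methyl anti to the C10 hydroxyl, which is 27.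

**Step 6.**
- Borylcupration may lose its branched regiochemistry on this β-branched chain.
- The catalyst may meet a mismatched substrate bias, so that facial selectivity at C9 is poor.

The fallback sets out from 12 and comes back at 13.
- Ozonolysis of 12 with NaBH4 work-up would give (3R,4S,5S)-5-(tert-butyldimethylsilyloxy)-4-[(tert-butyldimethylsilyloxy)methyl]-3-methylhexan-1-ol F5.
- Mitsunobu esterification with 19 would give (3R,4S,5S)-5-(tert-butyldimethylsilyloxy)-4-[(tert-butyldimethylsilyloxy)methyl]-3-methylhexyl 2,4,6-triisopropylbenzoate F6.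
- Deprotonation with s-BuLi/(−)-sparteine, capture with methylboronic acid pinacol ester and 1,2-migration of the methyl group should give 13 with C9 fixed by the diamine.

**Step 16.**
- The strong acid may dehydrate the β-hydroxy ketone once the dioxolane has opened.
- It may remove the hindered silyl ether only slowly.
- It may let tert-butyl cations alkylate the freed aniline.

The fallback sets out from 29 and comes back at 32, and it avoids strong protic acid by using orthogonal masks.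
- Olefination of 29 with commercial triethyl 4-phosphonocrotonate (LiHMDS) would give ethyl (2E,4E,6S,7R,9S,10R)-11-(2-{4-[(tert-butoxycarbonyl)amino]phenyl}-1,3-dioxolan-2-yl)-6-[(1S)-1-(tert-butyldimethylsilyloxy)ethyl]-10-hydroxy-7,9-dimethylundeca-2,4-dienoate F7.
- Saponification with LiOH while the ketal still blocks a retro-aldol would give the corresponding dienoic acid F8.
- TMSOTf/2,6-lutidine followed by methanol would remove the Boc group without protic acid and give the amino acid (2E,4E,6S,7R,9S,10R)-11-[2-(4-aminophenyl)-1,3-dioxolan-2-yl]-6-[(1S)-1-(tert-butyldimethylsilyloxy)ethyl]-10-hydroxy-7,9-dimethylundeca-2,4-dienoic acid F9.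
- Dilute aqueous HF in acetonitrile would then cleave the silyl ether and the dioxolane to give 32.

Further compounds
F1 | step 12 | (4R,5S,6S)-6-(tert-butyldimethylsilyloxy)-5-[(tert-butyldimethylsilyloxy)methyl]-4-methylheptan-2-one | C[C@H](O[Si](C)(C)C(C)(C)C)[C@H](CO[Si](C)(C)C(C)(C)C)[C@H](C)CC(C)=O
F2 | step 12 | (4R,5S,6S)-6-(tert-butyldimethylsilyloxy)-5-[(tert-butyldimethylsilyloxy)methyl]-4-methylhept-1-en-2-yl trifluoromethanesulfonate | C[C@H](O[Si](C)(C)C(C)(C)C)[C@H](CO[Si](C)(C)C(C)(C)C)[C@H](C)CC(=C)OS(=O)(=O)C(F)(F)F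
F3 | step 12 | tert-butyl N-{4-[2-(2-oxoethyl)-1,3-dioxolan-2-yl]phenyl}carbamate | O=CCC1(OCCO1)c1ccc(NC(=O)OC(C)(C)C)cc1
F4 | step 12 | tert-butyl N-[4-(2-{(2R,5R,6S,7S)-7-(tert-butyldimethylsilyloxy)-6-[(tert-butyldimethylsilyloxy)methyl]-2-hydroxy-5-methyl-3-methylideneoctyl}-1,3-dioxolan-2-yl)phenyl]carbamate | C[C@H](O[Si](C)(C)C(C)(C)C)[C@H](CO[Si](C)(C)C(C)(C)C)[C@H](C)CC(=C)[C@H](O)CC1(OCCO1)c1ccc(NC(=O)OC(C)(C)C)cc1
F5 | step 6 | (3R,4S,5S)-5-(tert-butyldimethylsilyloxy)-4-[(tert-butyldimethylsilyloxy)methyl]-3-methylhexan-1-ol | C[C@H](O[Si](C)(C)C(C)(C)C)[C@H](CO[Si](C)(C)C(C)(C)C)[C@H](C)CCO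
F6 | step 6 | (3R,4S,5S)-5-(tert-butyldimethylsilyloxy)-4-[(tert-butyldimethylsilyloxy)methyl]-3-methylhexyl 2,4,6-triisopropylbenzoate | C[C@H](O[Si](C)(C)C(C)(C)C)[C@H](CO[Si](C)(C)C(C)(C)C)[C@H](C)CCOC(=O)c1c(C(C)C)cc(C(C)C)cc1C(C)C
F7 | step 16 | ethyl (2E,4E,6S,7R,9S,10R)-11-(2-{4-[(tert-butoxycarbonyl)amino]phenyl}-1,3-dioxolan-2-yl)-6-[(1S)-1-(tert-butyldimethylsilyloxy)ethyl]-10-hydroxy-7,9-dimethylundeca-2,4-dienoate | C[C@H](O[Si](C)(C)C(C)(C)C)[C@H](/C=C/C=C/C(=O)OCC)[C@H](C)C[C@H](C)[C@H](O)CC1(OCCO1)c1ccc(NC(=O)OC(C)(C)C)cc1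
F8 | step 16 | (2E,4E,6S,7R,9S,10R)-11-(2-{4-[(tert-butoxycarbonyl)amino]phenyl}-1,3-dioxolan-2-yl)-6-[(1S)-1-(tert-butyldimethylsilyloxy)ethyl]-10-hydroxy-7,9-dimethylundeca-2,4-dienoic acid | C[C@H](O[Si](C)(C)C(C)(C)C)[C@H](/C=C/C=C/C(=O)O)[C@H](C)C[C@H](C)[C@H](O)CC1(OCCO1)c1ccc(NC(=O)OC(C)(C)C)cc1
F9 | step 16 | (2E,4E,6S,7R,9S,10R)-11-[2-(4-aminophenyl)-1,3-dioxolan-2-yl]-6-[(1S)-1-(tert-butyldimethylsilyloxy)ethyl]-10-hydroxy-7,9-dimethylundeca-2,4-dienoic acid | C[C@H](O[Si](C)(C)C(C)(C)C)[C@H](/C=C/C=C/C(=O)O)[C@H](C)C[C@H](C)[C@H](O)CC1(OCCO1)c1ccc(N)cc1
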